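Per cent of the two substrates charged together is the unit of both tables, so each substrate starts at 50.0%.

| flask | left-handed substrate | right-handed substrate | coupling partner | free catalyst | impurity | remark | time |
|---|---|---|---|---|---|---|---|
| west | 0.28 M | 0.28 M | 0.84 M | 0.56 mM | 80 µM | the very flask that is asked about, followed so far |  |
| north-west | 0.28 M | 0.28 M | 1.7 M | 0.56 mM | 80 µM | run made earlier |  |
| flask | 0.28 M | 0.28 M | 0.840 M | 0.56 mM | 80 µM |  | 1.0 h |

| run | time / min | right-handed substrate / % | left-handed substrate / % |
|---|---|---|---|
| west | 1.33 | 48 | 41 |
| west | 2.00 | 51 | 35 |
| west | 3.00 | 48 | 31 |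
| west | 5.00 | 46 | 21 |
| west | 8.00 | 45 | 16 |
| west | 12.0 | 41 | 8 |
| west | 20.0 | 33 | 2 |
| north-west | 2.00 | 50 | 25 |
| north-west | 3.00 | 46 | 20 |
| north-west | 4.00 | 43 | 18 |
| north-west | 6.00 | 42 | 8 |
| north-west | 10.0 | 36 | 2 |
| north-west | 15.0 | 28 | 3 |
| north-west | 25.0 | 17 | 0 |

(scatter of a reading: 1.5 percentage points)

- free catalyst is single-handed; left-handed substrate and right-handed substrate are mirror images of each other, charged as a racemate, each of them at the stated concentration
- steps under discussion: free catalyst + right-handed substrate <-> catalyst intermediate B; coupling partner + catalyst intermediate A -> free catalyst + left-handed product; free catalyst + left-handed substrate <-> catalyst intermediate A; free catalyst + impurity -> spent catalyst A; coupling partner + catalyst intermediate B -> free catalyst + right-handed product; left-handed product <-> right-handed product; coupling partner + free catalyst -> spent catalyst B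

- whether the excess of right-handed substrate over left-handed substrate among what is left of the two reaches 98% by 1.0 h (no / yes)
- the highest excess of right-handed substrate over left-handed substrate among what is left of the two up to 1.0 h

If the two substrates share one catalyst and each is consumed in proportion to its own concentration, the logarithm of the fraction left of c(left-handed substrate) stays a constant multiple of that of c(right-handed substrate). The west readings at 12.0 min, 8% left-handed and 41% right-handed, put this multiple at 9.23, the selectivity factor. An excess of 98% means a left-to-right ratio of 0.0101, so the factor places that excess at 28.6% of right-handed substrate. The west flask read 33% at 20.0 min, and its last two readings put the loss of right-handed substrate at 0.0271 min⁻¹, which gives an estimated crossing at 25.3 min.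

The weak link is that pair of readings and that late slope. The west pair at 20.0 min gives a factor of 7.75, which moves the target to 25.3%. Taking also the slower average rate of the first 12.0 min in the west flask, 0.0165 min⁻¹, gives an estimate of 36.1 min, still earlier than 1.0 h. This reckoning therefore commits to yes, with about 99.9% at 1.0 h on the cautious figures.

The forecast says yes and 99.9%, with the crossing near 25 min, adding “that last stretch is extrapolated”.

The west flask gives yes and >99.9%.

    free catalyst + right-handed substrate ⇌ catalyst intermediate B (K = 47.0 M⁻¹, k = 359 M⁻¹ min⁻¹)
    coupling partner + catalyst intermediate A → free catalyst + left-handed product (k = 416 M⁻¹ min⁻¹)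
    free catalyst + left-handed substrate ⇌ catalyst intermediate A (K = 14.0 M⁻¹, k = 4200 M⁻¹ min⁻¹)
    free catalyst + impurity → spent catalyst A (k = 20900 M⁻¹ min⁻¹)
    coupling partner + catalyst intermediate B → free catalyst + right-handed product (k = 18.7 M⁻¹ min⁻¹)
    left-handed product ⇌ right-handed product (k = 0.229 min⁻¹)
    coupling partner + free catalyst → spent catalyst B (k = 0.0158 M⁻¹ min⁻¹)

The west flask crosses at 0.577 h with 27.7% of right-handed substrate left, and its state at 0.500 h gives a factor of 8.82. In the north-west run, the factor 9.23 turns 17% of right-handed substrate at 25.0 min into 0.00237% of left-handed substrate, where 0% was read. Taking away the binding of left-handed substrate to free catalyst, both ways, turns the west excess at 1.0 h from >99.9% to −74.1%.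

The runs stem from a simulated flask on assumed constants; noise was put on by code.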